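**Assumptions (one line):** all four phenols are carried as MOM ethers until the last step, and the E/Z geometry of the trisubstituted alkene in 18–21 is irrelevant because it is destroyed in step 20. The six stereocentres are (2S,3S,4S,6S,3′S,5′S), read from the target SMILES. Simple reagents are not numbered.

## Retrosynthetic overview
1. The target comes from global MOM/TBS removal. C4-OH (axial) comes from L-Selectride reduction of an all-equatorial tetrahydropyran-4-one.
2. The ring is formed last, by thermodynamic oxa-Michael closure of a δ-hydroxy enone. This gives 2,6-cis-2,3-trans and is steered by C6-OH, which is set by a ketoreductase on a 1,3-diketone.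
3. The enone-dione comes from the Weinreb amide of an α-alkylidene ester (ester aldol with ArCHO, then dehydration) plus the enolate of 4-aryl-2-butanone.
4. C3′ and the E-styrene come from an Ireland–Claisen rearrangement of an (S)-allylic acetate, which is made by Noyori transfer hydrogenation of an ynone and Red-Al reduction.
5. C5′ comes first, by Ru-BINAP hydrogenation of a β-ketoester.

## Route

**Step 1**
Reactants: 1, 4-(4-hydroxyphenyl)butan-2-one
Product: 2, 4-[4-(methoxymethoxy)phenyl]butan-2-one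
Conditions: MOMCl, i-Pr2NEt, CH2Cl2, 0 °C → rt
Reagents that add atoms: MOMCl, COCCl
Why: Chemoselective O-alkylation of the phenol (MOM protection); the ketone is untouched.

**Step 2**
Reactants: 2
Product: 3, methyl 5-[4-(MOMO)phenyl]-3-oxopentanoate
Conditions: (MeO)2CO, NaH, cat. MeOH, THF, reflux
Reagents that add atoms: dimethyl carbonate, COC(=O)OC
Why: Claisen-type methoxycarbonylation occurs at the unhindered CH3, and the stabilised β-ketoester enolate drives the reaction to this regioisomer.

**Step 3**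
Reactants: 3
Product: 4, methyl (3S)-3-hydroxy-5-[4-(MOMO)phenyl]pentanoate
Conditions: Ru(OAc)2[(S)-BINAP] (0.5 mol %), H2 (50 bar), MeOH, 50 °C
Reagents that add atoms: none (H2 only)
Why: Noyori asymmetric hydrogenation of a β-ketoester proceeds through a chelated Ru-hydride and sets the first stereocentre (C5′, S) with high ee.

**Step 4**
Reactants: 4
Product: 5, the TBS ether of 4
Conditions: TBSCl, imidazole, DMF, rt
Reagents that add atoms: TBSCl, C[Si](C)(C(C)(C)C)Cl
Why: Standard silylation of the secondary alcohol, with no change at the stereocentre.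

**Step 5**
Reactants: 5
Product: 6, (3S)-3-(TBSO)-5-[4-(MOMO)phenyl]pentanal
Conditions: DIBAL-H (1.1 equiv), CH2Cl2, −78 °C
Reagents that add atoms: none
Why: At −78 °C the ester stops at the stable aluminate hemiacetal, which gives the aldehyde on work-up.

**Step 6**
Reactants: 6
Product: 7, the terminal alkyne (3S)-3-(TBSO)-1-[4-(MOMO)phenyl]hex-5-yne
Conditions: Bestmann–Ohira reagent, K2CO3, MeOH, 0 °C → rt
Reagents that add atoms: dimethyl (1-diazo-2-oxopropyl)phosphonate, CC(=O)C(=[N+]=[N-])P(=O)(OC)OC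
Why: Seyferth–Gilbert homologation under mild base suits the β-silyloxy aldehyde, and the remote stereocentre is unaffected.

**Step 7**
Reactants: 8, 4-hydroxybenzaldehyde
Product: 9, 4-(methoxymethoxy)benzaldehyde
Conditions: MOMCl, i-Pr2NEt, CH2Cl2, 0 °C → rt
Reagents that add atoms: MOMCl, COCCl
Why: MOM protection of the phenol; the aldehyde is untouched.

**Step 8**
Reactants: 7, 9
Product: 10, propargylic alcohol (C1 epimer mixture, C5′ = S)
Conditions: n-BuLi (1.05 equiv), THF, −78 °C; then 9
Reagents that add atoms: none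
Why: Lithium acetylide 1,2-addition to the aldehyde; C1 is later oxidised, so its configuration is irrelevant.

**Step 9**
Reactants: 10
Product: 11, ynone
Conditions: activated MnO2 (10 equiv), CH2Cl2, rt
Reagents that add atoms: none
Why: MnO2 selectively oxidises the benzylic/propargylic alcohol and leaves the OTBS, MOM and alkyne groups intact.

**Step 10**
Reactants: 11
Product: 12, (1R,5S)-propargylic alcohol
Conditions: RuCl[(S,S)-TsDPEN](p-cymene) (1 mol %), i-PrOH, 28 °C
Reagents that add atoms: none (H transfer from i-PrOH)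
Why: Noyori asymmetric transfer hydrogenation of an aryl ynone is catalyst-controlled, with aryl acting as the large group and alkynyl as the small group, so the remote C5′ centre is irrelevant. It gives the (R)-propargylic alcohol; use (R,R)-catalyst if the sense is found opposite.

**Step 11**
Reactants: 12
Product: 13, (1S,2E,5S)-allylic alcohol
Conditions: Red-Al (2.5 equiv), THF, 0 °C → rt
Reagents that add atoms: none
Why: Alkoxide-directed trans-hydroalumination gives the E-alkene stereospecifically. C1 is unchanged, but its descriptor becomes S because the CIP priorities of aryl and alkenyl swap.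

**Step 12**
Reactants: 13
Product: 14, allylic acetate of 13
Conditions: Ac2O, Et3N, DMAP (cat.), CH2Cl2, 0 °C → rt
Reagents that add atoms: Ac2O, CC(=O)OC(C)=O
Why: Base-mediated acylation avoids ionising the electron-rich benzylic allylic alcohol.

**Step 13**
Reactants: 14
Product: 15, (3R,5S)-acid, Ar–CH=CH–CH(CH2CO2H)–CH2–CH(OTBS)–CH2CH2Ar
Conditions: LDA (2.4 equiv), TMSCl (2.6 equiv, in situ quench), THF, −78 °C → rt, 12 h; then 1 M citric acid
Reagents that add atoms: none (silyl ester hydrolysed on work-up)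
Why: Ireland–Claisen rearrangement through a chair transition state with aryl equatorial gives the E-styrene. The suprafacial [3,3] shift transfers the (S)-carbinol configuration to C3′, which has the target spatial arrangement; this centre is named R in 15 only because the CIP priorities differ.

**Step 14**
Reactants: 15
Product: 16, methyl ester of 15
Conditions: TMSCHN2, MeOH/PhMe, 0 °C
Reagents that add atoms: trimethylsilyldiazomethane, C[Si](C)(C)C=[N+]=[N-]
Why: Mild diazoalkane methylation; no base is present, so C3′ cannot epimerise.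

**Step 15**
Reactants: 16, 9
Product: 17, β-hydroxy ester (mixture of C2/carbinol epimers, C3′ = S, C5′ = S)
Conditions: LDA (1.1 equiv), THF, −78 °C; then 9, −78 °C
Reagents that add atoms: none
Why: Ester-enolate aldol, which is regiospecific because the ester has only one α-carbon. The two new centres are destroyed in step 16.

**Step 16**
Reactants: 17
Product: 18, α-alkylidene ester (E/Z mixture)
Conditions: MsCl, Et3N, DMAP (cat.), CH2Cl2, 0 °C → rt
Reagents that add atoms: none (the mesylate is lost)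
Why: E1cB elimination of the benzylic mesylate with Et3N; only a weak base is used to protect the acidic, doubly allylic C3′–H.

**Step 17**
Reactants: 18
Product: 19, Weinreb amide
Conditions: MeNH(OMe)·HCl, i-PrMgCl (4 equiv), THF, −20 → 0 °C
Reagents that add atoms: N,O-dimethylhydroxylamine hydrochloride, CNOC.Cl
Why: The magnesium amide transamidates the ester; the β-aryl enoate is a poor Michael acceptor, so conjugate addition is avoided.

**Step 18**
Reactants: 19, 2
Product: 20, enone-1,3-dione, ArCH2CH2C(=O)CH2C(=O)C(=CHAr)–CH(CH=CHAr)CH2CH(OTBS)CH2CH2Ar (Ar = 4-MOMO-C6H4)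
Conditions: 2 (2.5 equiv) + LDA (2.4 equiv), THF, −78 °C; add 19, −78 → 0 °C
Reagents that add atoms: none
Why: Weinreb acylation of the kinetic lithium enolate at the terminal CH3 of 2 gives the C5–C6 unit. The excess enolate leaves no free base to touch C3′–H, and the chelated tetrahedral intermediate prevents over-addition.

**Step 19**
Reactants: 20
Product: 21, δ-hydroxy enone with (6S)-OH
Conditions: (S)-selective ketoreductase (KRED), NADP+ (cat.), GDH/D-glucose, KPi pH 7/DMSO 4:1, 30 °C
Reagents that add atoms: none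
Why: The enzyme reduces the unhindered dialkyl C6 ketone by Prelog-type hydride delivery to give the (S)-alcohol. The hindered, push–pull conjugated C4 carbonyl is not reduced, so C6 is set by catalyst control.

**Step 20**
Reactants: 21
Product: 22, (2S,3R,6S)-2,6-cis-THP-4-one (3R is the CIP label; spatially the same centre as 3S in the target)
Conditions: DBU (0.5 equiv), toluene, rt → 40 °C, 24 h
Reagents that add atoms: none
Why: Reversible intramolecular oxa-Michael addition settles in the chair with C2-aryl, C3-alkyl and C6-alkyl all equatorial (2,6-cis, 2,3-trans); C6 (S) fixes C2 and C3, and the enolisable C3 epimerises to equatorial.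

**Step 21**
Reactants: 22
Product: 23, (2S,3S,4S,6S)-THP-4-ol (fully protected)
Conditions: L-Selectride (1.5 equiv), THF, −78 °C
Reagents that add atoms: none
Why: The bulky hydride attacks equatorially, giving the axial 4-OH cis to the equatorial C3 substituent, as in the target.

**Step 22**
Reactants: 23
Product: 24, the C5′-alcohol (TBS removed, MOM groups retained)
Conditions: TBAF (3 equiv), THF, 0 °C → rt
Reagents that add atoms: none
Why: Fluoride cleaves the secondary TBS ether; the MOM acetals, styrene and THP are unaffected.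

**Step 23**
Reactants: 24
Product: 25, Blepharocalyxin C
Conditions: ZnBr2 (6 equiv), n-PrSH (10 equiv), CH2Cl2, 0 °C → rt, 30 min
Reagents that add atoms: none
Why: Soft Lewis-acid/thiol cleavage of the MOM acetals avoids strong protic acid, which could ionise the electron-rich benzylic C2–O bond.

## Compound list
1 | 4-(4-hydroxyphenyl)butan-2-one | CC(=O)CCc1ccc(O)cc1 | starting material
2 | 4-[4-(MOMO)phenyl]butan-2-one | CC(=O)CCc1ccc(OCOC)cc1 | intermediate
3 | methyl 5-[4-(MOMO)phenyl]-3-oxopentanoate | COC(=O)CC(=O)CCc1ccc(OCOC)cc1 | intermediate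
4 | methyl (3S)-3-hydroxy-5-[4-(MOMO)phenyl]pentanoate | COC(=O)C[C@@H](O)CCc1ccc(OCOC)cc1 | intermediate
5 | methyl (3S)-3-(TBSO)-5-[4-(MOMO)phenyl]pentanoate | COC(=O)C[C@@H](O[Si](C)(C)C(C)(C)C)CCc1ccc(OCOC)cc1 | intermediate
6 | (3S)-3-(TBSO)-5-[4-(MOMO)phenyl]pentanal | O=CC[C@@H](O[Si](C)(C)C(C)(C)C)CCc1ccc(OCOC)cc1 | intermediate
7 | tert-butyl({(3S)-1-[4-(MOMO)phenyl]hex-5-yn-3-yl}oxy)dimethylsilane | C#CC[C@@H](O[Si](C)(C)C(C)(C)C)CCc1ccc(OCOC)cc1 | intermediate
8 | 4-hydroxybenzaldehyde | O=Cc1ccc(O)cc1 | starting material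
9 | 4-(methoxymethoxy)benzaldehyde | O=Cc1ccc(OCOC)cc1 | intermediate
10 | (5S)-5-(TBSO)-1,7-bis[4-(MOMO)phenyl]hept-2-yn-1-ol (C1 epimers) | COCOc1ccc(C(O)C#CC[C@@H](O[Si](C)(C)C(C)(C)C)CCc2ccc(OCOC)cc2)cc1 | intermediate
11 | (5S)-5-(TBSO)-1,7-bis[4-(MOMO)phenyl]hept-2-yn-1-one | COCOc1ccc(C(=O)C#CC[C@@H](O[Si](C)(C)C(C)(C)C)CCc2ccc(OCOC)cc2)cc1 | intermediate
12 | (1R,5S)-5-(TBSO)-1,7-bis[4-(MOMO)phenyl]hept-2-yn-1-ol | COCOc1ccc([C@@H](O)C#CC[C@@H](O[Si](C)(C)C(C)(C)C)CCc2ccc(OCOC)cc2)cc1 | intermediate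
13 | (1S,2E,5S)-5-(TBSO)-1,7-bis[4-(MOMO)phenyl]hept-2-en-1-ol | COCOc1ccc([C@@H](O)/C=C/C[C@@H](O[Si](C)(C)C(C)(C)C)CCc2ccc(OCOC)cc2)cc1 | intermediate
14 | acetate of 13 | COCOc1ccc([C@@H](OC(C)=O)/C=C/C[C@@H](O[Si](C)(C)C(C)(C)C)CCc2ccc(OCOC)cc2)cc1 | intermediate
15 | (3R,5S)-5-(TBSO)-7-[4-(MOMO)phenyl]-3-{(E)-2-[4-(MOMO)phenyl]ethenyl}heptanoic acid | OC(=O)C[C@H](/C=C/c1ccc(OCOC)cc1)C[C@@H](O[Si](C)(C)C(C)(C)C)CCc1ccc(OCOC)cc1 | intermediate
16 | methyl ester of 15 | COC(=O)C[C@H](/C=C/c1ccc(OCOC)cc1)C[C@@H](O[Si](C)(C)C(C)(C)C)CCc1ccc(OCOC)cc1 | intermediate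
17 | methyl (3S,5S)-2-{hydroxy[4-(MOMO)phenyl]methyl}-analogue of 16 (epimer mixture at C2/carbinol) | COC(=O)C(C(O)c1ccc(OCOC)cc1)[C@H](/C=C/c1ccc(OCOC)cc1)C[C@@H](O[Si](C)(C)C(C)(C)C)CCc1ccc(OCOC)cc1 | intermediate
18 | methyl (3S,5S)-2-{[4-(MOMO)phenyl]methylidene}-analogue (E/Z) | COC(=O)C(=Cc1ccc(OCOC)cc1)[C@H](/C=C/c1ccc(OCOC)cc1)C[C@@H](O[Si](C)(C)C(C)(C)C)CCc1ccc(OCOC)cc1 | intermediate
19 | N-methoxy-N-methyl amide of the acid corresponding to 18 | CON(C)C(=O)C(=Cc1ccc(OCOC)cc1)[C@H](/C=C/c1ccc(OCOC)cc1)C[C@@H](O[Si](C)(C)C(C)(C)C)CCc1ccc(OCOC)cc1 | intermediate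
20 | enone-1,3-dione from 19 + 2 (3′S,5′S) | COCOc1ccc(/C=C/[C@H](C[C@@H](O[Si](C)(C)C(C)(C)C)CCc2ccc(OCOC)cc2)C(=Cc2ccc(OCOC)cc2)C(=O)CC(=O)CCc2ccc(OCOC)cc2)cc1 | intermediate
21 | 20 with (6S)-OH in place of the C6 ketone | COCOc1ccc(/C=C/[C@H](C[C@@H](O[Si](C)(C)C(C)(C)C)CCc2ccc(OCOC)cc2)C(=Cc2ccc(OCOC)cc2)C(=O)C[C@@H](O)CCc2ccc(OCOC)cc2)cc1 | intermediate
22 | (2S,3R,6S)-2,6-cis-THP-4-one bearing the (1E,3S,5S)-5-(TBSO)-1,7-diarylhept-1-en-3-yl side chain at C3 | COCOc1ccc(/C=C/[C@H](C[C@@H](O[Si](C)(C)C(C)(C)C)CCc2ccc(OCOC)cc2)[C@@H]2[C@@H](c3ccc(OCOC)cc3)O[C@@H](CCc3ccc(OCOC)cc3)CC2=O)cc1 | intermediate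
23 | (2S,3S,4S,6S)-THP-4-ol, fully protected | COCOc1ccc(/C=C/[C@H](C[C@@H](O[Si](C)(C)C(C)(C)C)CCc2ccc(OCOC)cc2)[C@@H]2[C@@H](c3ccc(OCOC)cc3)O[C@@H](CCc3ccc(OCOC)cc3)C[C@@H]2O)cc1 | intermediate
24 | 23 with free C5′-OH (MOM groups retained) | COCOc1ccc(/C=C/[C@H](C[C@@H](O)CCc2ccc(OCOC)cc2)[C@@H]2[C@@H](c3ccc(OCOC)cc3)O[C@@H](CCc3ccc(OCOC)cc3)C[C@@H]2O)cc1 | intermediate
25 | Blepharocalyxin C | Oc1ccc(/C=C/[C@H](C[C@@H](O)CCc2ccc(O)cc2)[C@@H]2[C@@H](c3ccc(O)cc3)O[C@@H](CCc3ccc(O)cc3)C[C@@H]2O)cc1 | target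

**Total steps:** 23. **Longest linear sequence:** 22 (1 → 2 → 3 → 4 → 5 → 6 → 7 → 10 → … → 25; step 7 is a side branch).

## Three steps most likely to fail
1. **Step 19, ketoreductase on the enone-dione.** Regioselectivity (C6 versus C4) and ee depend on finding a suitable enzyme for this bulky, partly enolised substrate.
   Fallback: treat 19 with MeMgBr to give the methyl enone, convert it to its α′-silyl dienol ether, and add 3-[4-(MOMO)phenyl]propanal in a chiral-Lewis-acid (Ti/BINOL) Mukaiyama aldol to set C6 directly.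
2. **Step 20, oxa-Michael closure.** The push–pull enone is deactivated, and the γ-H at C3′ could epimerise or isomerise under base.
   Fallback: skip the dehydration in step 16, carry the C2 benzylic alcohol through steps 17–19, close the ring by Lewis-acid SN1 etherification (Bi(OTf)3), then equilibrate C3 through the C4 ketone.
3. **Step 13, Ireland–Claisen of the electron-rich benzylic acetate.** Ionisation of the acetate could erode chirality transfer.
   Fallback: Rh/chiral-diene 1,4-addition of (E)-4-(MOMO)styrylboronic acid to the enoate obtained from 6 (HWE with trimethyl phosphonoacetate), which gives ester 16 directly and removes steps 8–15 and 7.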